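## Structural features

The target is a flavanone: benzene ring A is fused to dihydropyranone ring C (O1, C2, C3, C4, C4a, C8a), and a 2-hydroxy-6-methoxyphenyl ring B is attached at C2. Ring A is fully substituted, with a free hydroxyl at C5 hydrogen-bonded to the C4 ketone and methoxyls at C6, C7 and C8. C2 is the only stereocentre (S); it is benzylic to an aryl ring with two ortho oxygens, carries the ring oxygen, lies β to the ketone, and has no stereogenic neighbour. This position is fragile in two ways: base opens the C2–O1 bond by retro-oxa-Michael reaction to the 2'-hydroxychalcone, and acid or a Lewis acid can ionise the same bond to a well-stabilised benzylic cation; both paths racemise. Two phenols must be free at the end while four methyl ethers remain, and the C5 oxygen must be distinguished from its three methoxy neighbours. The real difficulty is therefore to set C2 next to a di-ortho-substituted aryl group, to close ring C on a hexasubstituted benzene without disturbing C2, and to finish without strong acid, strong base or a Lewis acid. The key step exploits the C3–C4 bond, which joins the ketone carbon on ring A to the methylene next to C2: with the ketone written as its silyl enol ether, C3=C4 is an enol-ether alkene that metathesis can form from a 1-silyloxyvinyl group on C4a and a vinyl group on C2 of a chiral aryl allyl ether. A second feature is used earlier: 2,6-dihydroxy-3,4,5-trimethoxyacetophenone has a mirror plane, so either hydroxyl can become O1 and the other is then the C5 hydroxyl.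

## Logic of the disconnections

**18 to 17.** The C3–H bond and the O–H bonds at C5 and C2' are exchanged for three O–Si bonds (C4 enol silane, two aryl silyl ethers). All three leave with buffered fluoride in one operation, so the β-aryloxy ketone exists only in the last flask and no Lewis acid or hydrogenation meets the finished flavanone; a methyl ether at C5 or a benzyl ether on ring B would each cost such a step. The skeleton is unchanged. The forward step must stay near neutral.

**17 to 16.** The C3=C4 double bond is cut, which opens ring C. This turns a bicyclic chromene into an aryl allyl ether with two terminal alkenes and leaves C2 untouched. The forward metathesis must engage a hindered, electron-rich 1,1-disubstituted alkene and must not let the allylic double bond migrate.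

**16 to 15.** The O–Si bonds of the enol silane and of the C5 silyl ether are cut. Both can be formed in one flask from a hydroxy ketone, so the stable carbonyl compound is regained at no cost in steps. The forward enolisation must not ionise the benzylic, allylic C2–O1 bond.

**15 to 7 and 13 (through 14).** The C2–O1 bond is cut. It is the one bond at the stereocentre that a catalytic asymmetric allylic substitution can form while also delivering the vinyl group needed for ring closure. The molecule falls into a ring A half and a ring B half of similar size, and the mirror symmetry of 7 removes any regiochemical question. The forward step must be branched-selective and enantioselective at an allyl terminus bearing a di-ortho-substituted aryl group, and must stop at mono-allylation.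

**13 to 12.** The carbonate C–O bond is cut. The carbonate is needed only as a leaving group that supplies its own base on ionisation. The forward acylation must be cold and quick, because the electron-rich cinnamyl system ionises easily.

**12 to 11.** The two C–H bonds at the carbinol carbon are cut (alcohol back to ester). This allows the alkene to be made by a reliable olefination. The forward reduction must be 1,2-selective.

**11 to 9 and 10.** The Cα=Cβ double bond is cut. This gives an aldehyde and a commercial phosphonate. The forward olefination must give the E isomer, which the iridium step requires.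

**9 to 8.** The O–Si bond on ring B is cut. The protecting group chosen is stable to hydride, phosphonate anion, aryloxide and ruthenium carbene, and is removed by fluoride. The forward silylation must overcome the hydrogen bond to the aldehyde.

**7 to 6.** One O–CH3 bond is re-formed in the backward sense (the methyl ether next to the carbonyl). The Lewis-acid demethylation is thus placed on a robust achiral ketone, not on the flavanone. The forward step must cleave only the carbonyl-flanked ether.

**6 to 4 (through 5).** The ring C–C(acyl) bond is cut. Only one ring position of 4 is free, so the acylation has no regiochemical alternative. The forward step must acylate a crowded position without cleaving ethers.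

**4 to 1 (through 2 and 3).** The ring C–O bond of the phenol is cut. The symmetric commercial tetraether 1 has two equivalent ring hydrogens. The forward step must hydroxylate once and must not over-oxidise an electron-rich phenol.

## Other disconnections considered

**Alternative 1:** Ring B is removed entirely. C1'–C2', C2'–C3' and C5'–C6' are cut, leaving cyclobut-2-en-1-one A1 and the chromanone ynol ether A2.

- Forward step: on heating, A1 would open to vinylketene and add [2+2] to the electron-rich alkyne of A2. The new vinylcyclobutenone would open again and close by 6π electrocyclisation to the phenol A3. The mechanism itself places the hydroxyl and the methoxyl on either side of C1'.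
- In its favour: the plan is highly convergent. The substitution pattern of ring B is not a matter of selectivity, and the ring B hydroxyl appears unprotected; on both points it is better than the chosen plan. On paper it is also shorter, at perhaps seven or eight steps from a chromone.
- Against it here: A1 is volatile and polymerises, and the ynol ether of A2 is sensitive to acid and heat. A2 is a β-alkynyl β-aryloxy ketone, so retro-oxa-Michael opening to an ynone is easy at the temperatures the cascade needs, and C2 is at risk in the very step meant to preserve it. A2 would also need an asymmetric conjugate alkynylation with an alkoxyacetylide, a nucleophile for which that reaction type is not established. A3 still carries the C5 methyl ether, so a Lewis-acid demethylation must be run on the finished, ionisable flavanone.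
- Comparison: the two plans are equal in that neither creates the stereocentre in its key step. The chosen plan runs its key step on a masked ketone at lower temperature and ends without a Lewis acid.

**Alternative 2:** The O1–C8a bond is cut, which reveals the β-hydroxyacyl quinone A4.

- Forward step: the C2 hydroxyl would add in a 6-endo oxa-Michael fashion to the unsubstituted quinone carbon next to the acyl group. Enolisation would then aromatise ring A to the 5,8-hydroquinone A5.
- In its favour: the closure needs no metal and should run at room temperature. The C5 hydroxyl is formed free and chelated without any protecting group, a point on which the alternative is at least the equal of the chosen plan. The later methylation at O8 should be selective because the C5 hydroxyl is chelated. A polar closure of this kind is also mechanistically simpler than a hindered metathesis.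
- Against it here: A4 combines a β-hydroxy ketone, prone to dehydration to the enone (which destroys C2) and to retro-aldol cleavage, with a strongly oxidising acylquinone next to a benzylic alcohol. A5 is an electron-rich hydroquinone that would reoxidise in air. O8-methylation and debenzylation still follow the key step. Making A4 requires an asymmetric acetate aldol on a di-ortho-substituted benzaldehyde and an oxidative demethylation in the presence of that aldol.
- Comparison: step economy is about equal to the chosen plan. The chosen plan carries C2 as a robust aryl ether rather than as a free aldol.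

**Alternative 3:** Ring A is dismantled. The C8–C8a bond is cut and the other ring A carbons are traced back to dimethyl squarate A6, by way of the cyclobutenone A7.

- Forward step: heating A7 would open the four-membered ring to a dienylketene. This would close onto the enol-ether carbon of the dihydropyran and tautomerise to the phenol A8.
- In its favour: the hexasubstituted ring is built with the origin of every oxygen fixed. The cascade is thermal and catalyst-free and is probably more dependable than an enol ether metathesis on a crowded arene; on mechanism the alternative is the better plan.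
- Against it here: A8 has the wrong oxygen pattern for this target. The free hydroxyl is at C8 and the methyl ether at C5, while the target needs the reverse, and C4 is at the alcohol level. Methylation, desilylation, oxidation, a late Lewis-acid demethylation at C5 and debenzylation must follow. The C4 stereocentre is made only to be destroyed. The vinyllithium precursor of A7 needs its own enantioselective dihydropyranone synthesis and is a glycal-type enol ether that ionises readily at C2.
- Comparison: on step economy the alternative is clearly worse (about fifteen steps). The two plans are equal in carrying a pre-set C2 through the key step.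

Key step: step 10

Assumption: in step 8, L is the (Sa,Sc,Sc) phosphoramidite from 1,1'-bi-2-naphthol and bis[1-(2-methoxyphenyl)ethyl]amine; this ligand series is taken to give the S ether, and if the sense at this hindered terminus proves opposite, the mirror-image ligand is used and nothing else changes.

Remark: C2 has the same spatial arrangement in 15, 16, 17 and 18 and is S in all four, because the oxygen ranks above the aryl carbon and the aryl carbon above C3 (or the vinyl carbon) at every stage.

## Route

Step 1
Reactants: 1 1,2,3,4-tetramethoxybenzene
Product: 4 2,3,4,5-tetramethoxyphenol, via aryllithium 2 (not isolated), via dimethyl arylboronate 3 (not isolated)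
Conditions: n-BuLi, TMEDA, THF, 0 °C; B(OMe)3, −78 °C to rt; AcOH, 30% aq. H2O2, 0 °C to rt
Reagents that add atoms: hydrogen peroxide, OO
Why: Methoxy-directed ortho-lithiation can occur only at the two equivalent ring hydrogens; the aryllithium is borylated and the boronate undergoes ipso-oxidation (1,2-aryl shift from boron to oxygen) to the phenol, the acidic peroxide medium limiting over-oxidation of the electron-rich product.

Step 2
Reactants: 4 2,3,4,5-tetramethoxyphenol
Product: 6 1-(2-hydroxy-3,4,5,6-tetramethoxyphenyl)ethan-1-one, via difluoroboron chelate 5 (not isolated)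
Conditions: AcOH, BF3·OEt2, 70 °C; then H2O, EtOH, 60 °C
Reagents that add atoms: acetic acid, CC(=O)O
Why: Friedel–Crafts C-acylation (Fries-type) by the BF3-activated acid at the single open ring position, ortho to the hydroxyl; the product is held as its O,O-difluoroboron chelate and is hydrolysed to the hydrogen-bonded hydroxy ketone.

Step 3
Reactants: 6 1-(2-hydroxy-3,4,5,6-tetramethoxyphenyl)ethan-1-one
Product: 7 1-(2,6-dihydroxy-3,4,5-trimethoxyphenyl)ethan-1-one
Conditions: BCl3 (3 equiv), CH2Cl2, −78 to 0 °C; H2O
Reagents that add atoms: none
Why: Chelation-directed ether cleavage: boron bound to the carbonyl oxygen activates the flanking methoxyl for chloride attack on its methyl group (selective ortho-demethylation of aryl ketones); the product has a mirror plane, so its two hydroxyls are equivalent.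

Step 4
Reactants: 8 2-hydroxy-6-methoxybenzaldehyde
Product: 9 2-methoxy-6-(triisopropylsilyloxy)benzaldehyde
Conditions: TIPSCl, imidazole, DMAP (cat.), DMF, rt
Reagents that add atoms: chlorotri(propan-2-yl)silane, CC(C)[Si](Cl)(C(C)C)C(C)C
Why: Standard silylation of a phenol; the bulky aryl silyl ether should survive hydride, phosphonate anion, aryloxide and ruthenium carbene and leaves with fluoride at the end.

Step 5
Reactants: 9 2-methoxy-6-(triisopropylsilyloxy)benzaldehyde; 10 triethyl phosphonoacetate
Product: 11 ethyl (E)-3-[2-methoxy-6-(triisopropylsilyloxy)phenyl]prop-2-enoate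
Conditions: NaH, THF, 0 °C to rt
Reagents that add atoms: none
Why: Horner–Wadsworth–Emmons olefination; the stabilised phosphonate anion adds reversibly and the E-alkene results from the more stable oxaphosphetane, reinforced by the two ortho substituents.

Step 6
Reactants: 11 ethyl (E)-3-[2-methoxy-6-(triisopropylsilyloxy)phenyl]prop-2-enoate
Product: 12 (E)-3-[2-methoxy-6-(triisopropylsilyloxy)phenyl]prop-2-en-1-ol
Conditions: i-Bu2AlH (2.2 equiv), CH2Cl2, −78 to 0 °C; aq. KNaC4H4O6 (potassium sodium tartrate)
Reagents that add atoms: none
Why: 1,2-Reduction of an α,β-unsaturated ester to the allylic alcohol by an aluminium hydride; alkene geometry and the silyl ether are not affected.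

Step 7
Reactants: 12 (E)-3-[2-methoxy-6-(triisopropylsilyloxy)phenyl]prop-2-en-1-ol
Product: 13 (E)-3-[2-methoxy-6-(triisopropylsilyloxy)phenyl]prop-2-en-1-yl methyl carbonate
Conditions: ClCO2Me, pyridine, CH2Cl2, 0 °C
Reagents that add atoms: methyl chloroformate, COC(=O)Cl
Why: O-Acylation of a primary alcohol; the carbonate is the leaving group for the allylation and releases CO2 and methoxide on ionisation.

Step 8
Reactants: 7 1-(2,6-dihydroxy-3,4,5-trimethoxyphenyl)ethan-1-one; 13 (E)-3-[2-methoxy-6-(triisopropylsilyloxy)phenyl]prop-2-en-1-yl methyl carbonate
Product: 15 1-[2-hydroxy-3,4,5-trimethoxy-6-({(1S)-1-[2-methoxy-6-(triisopropylsilyloxy)phenyl]prop-2-en-1-yl}oxy)phenyl]ethan-1-one, via lithium phenolate 14 (not isolated)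
Conditions: 7 (1.5 equiv), LiN(SiMe3)2 (1.5 equiv), THF, 0 °C; then 13, [Ir(cod)Cl]2 (2 mol%), L (4 mol%, cyclometalated beforehand with n-PrNH2), THF, rt to 40 °C
Reagents that add atoms: none
Why: Iridium-catalysed asymmetric allylic etherification: the cyclometalated monovalent iridium phosphoramidite complex ionises the linear carbonate to an η3-allyl complex and the lithium aryloxide attacks the aryl-bearing terminus anti to the metal, giving the branched ether; the configuration at C2 is set by the ligand (catalyst control of the allyl face), and the excess of mirror-symmetric 7 together with chelation of the remaining hydroxyl should hold back a second allylation.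

Step 9
Reactants: 15 1-[2-hydroxy-3,4,5-trimethoxy-6-({(1S)-1-[2-methoxy-6-(triisopropylsilyloxy)phenyl]prop-2-en-1-yl}oxy)phenyl]ethan-1-one
Product: 16 (1S)-1-[2-methoxy-6-(triisopropylsilyloxy)phenyl]prop-2-en-1-yl 3-(tert-butyldimethylsilyloxy)-2-[1-(tert-butyldimethylsilyloxy)vinyl]-4,5,6-trimethoxyphenyl ether
Conditions: TBSOTf (2.6 equiv), Et3N (5 equiv), CH2Cl2, −78 to 0 °C
Reagents that add atoms: tert-butyldimethylsilyl trifluoromethanesulfonate, CC(C)(C)[Si](C)(C)OS(=O)(=O)C(F)(F)F
Why: Soft enolisation: the silyl triflate activates the carbonyl and Et3N removes a methyl proton to give the only possible enol silane, and the chelated phenol is silylated in the same flask; the amine excess and low temperature keep acid and free silyl cation away from the ionisable C2–O1 bond.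

Step 10
Reactants: 16 (1S)-1-[2-methoxy-6-(triisopropylsilyloxy)phenyl]prop-2-en-1-yl 3-(tert-butyldimethylsilyloxy)-2-[1-(tert-butyldimethylsilyloxy)vinyl]-4,5,6-trimethoxyphenyl ether
Product: 17 (2S)-4,5-bis(tert-butyldimethylsilyloxy)-6,7,8-trimethoxy-2-[2-methoxy-6-(triisopropylsilyloxy)phenyl]-2H-chromene
Conditions: second-generation Grubbs catalyst (H2IMes)(PCy3)Cl2Ru=CHPh (10 mol%), 1,4-benzoquinone (20 mol%), toluene (0.005 M), 70 °C, Ar sparge
Reagents that add atoms: none
Why: After phosphine loss, the ruthenium carbene undergoes [2+2] addition and cycloreversion with the monosubstituted vinyl group on C2, which places the metal on C3. This alkylidene then adds across the tethered 1,1-disubstituted enol ether with ruthenium on the terminal CH2 and C3 bonded to C4, and cycloreversion of the ruthenacyclobutane releases the C3=C4 bond and Ru=CH2, which carries the chain with loss of ethene. The closest known reaction type is the ring-closing ene–enol ether metathesis of aryl silyl enol ethers bearing an ortho N-allyl or O-allyl tether, which gives cyclic silyl enol ethers with second-generation ruthenium carbenes. Ring C closes as a six-membered ring with the new alkene inside it, the two alkenes being held within reach by the O1 tether and their ortho relationship on ring A. No stereocentre is formed, and C2 is retained because none of its bonds takes part. The step needs initiation at the vinyl group, which the substrate secures because the enol ether is 1,1-disubstituted, electron-rich and flanked by two ortho substituents, so that loading there (which would give an inert Fischer-type carbene) is slow. It also needs the allylic double bond not to migrate towards O1, which would erase C2; 1,4-benzoquinone intercepts ruthenium hydrides, and dilution with argon sparging favours closure over dimerisation and removes ethene.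

Step 11
Reactants: 17 (2S)-4,5-bis(tert-butyldimethylsilyloxy)-6,7,8-trimethoxy-2-[2-methoxy-6-(triisopropylsilyloxy)phenyl]-2H-chromene
Product: 18 (2S)-5-hydroxy-2-(2-hydroxy-6-methoxyphenyl)-6,7,8-trimethoxychroman-4-one
Conditions: Bu4NF (5 equiv), AcOH (6 equiv), THF, 0 °C to rt
Reagents that add atoms: none
Why: Fluoride-induced desilylation: the enol silane gives the enolate, which the acetic acid buffer protonates at C3 to the C4 ketone, and both aryl silyl ethers are cleaved to phenols; the near-neutral medium avoids the enolate and phenoxide conditions under which ring C opens by retro-oxa-Michael reaction, so C2 should remain S.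

## Compound list

1 | 1,2,3,4-tetramethoxybenzene | COc1ccc(OC)c(OC)c1OC | starting material
2 | (2,3,4,5-tetramethoxyphenyl)lithium | [Li]c1cc(OC)c(OC)c(OC)c1OC | intermediate
3 | dimethyl (2,3,4,5-tetramethoxyphenyl)boronate | COB(OC)c1cc(OC)c(OC)c(OC)c1OC | intermediate
4 | 2,3,4,5-tetramethoxyphenol | Oc1cc(OC)c(OC)c(OC)c1OC | intermediate
5 | 2,2-difluoro-5,6,7,8-tetramethoxy-4-methyl-1,3,2-benzodioxaborinine (O,O-difluoroboron chelate of 6) | CC1=[O+][B-](F)(F)Oc2c(OC)c(OC)c(OC)c(OC)c12 | intermediate
6 | 1-(2-hydroxy-3,4,5,6-tetramethoxyphenyl)ethan-1-one | CC(=O)c1c(O)c(OC)c(OC)c(OC)c1OC | intermediate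
7 | 1-(2,6-dihydroxy-3,4,5-trimethoxyphenyl)ethan-1-one | CC(=O)c1c(O)c(OC)c(OC)c(OC)c1O | intermediate
8 | 2-hydroxy-6-methoxybenzaldehyde | COc1cccc(O)c1C=O | starting material
9 | 2-methoxy-6-(triisopropylsilyloxy)benzaldehyde | COc1cccc(O[Si](C(C)C)(C(C)C)C(C)C)c1C=O | intermediate
10 | triethyl phosphonoacetate | CCOC(=O)CP(=O)(OCC)OCC | starting material
11 | ethyl (E)-3-[2-methoxy-6-(triisopropylsilyloxy)phenyl]prop-2-enoate | CCOC(=O)/C=C/c1c(OC)cccc1O[Si](C(C)C)(C(C)C)C(C)C | intermediate
12 | (E)-3-[2-methoxy-6-(triisopropylsilyloxy)phenyl]prop-2-en-1-ol | OC/C=C/c1c(OC)cccc1O[Si](C(C)C)(C(C)C)C(C)C | intermediate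
13 | (E)-3-[2-methoxy-6-(triisopropylsilyloxy)phenyl]prop-2-en-1-yl methyl carbonate | COC(=O)OC/C=C/c1c(OC)cccc1O[Si](C(C)C)(C(C)C)C(C)C | intermediate
14 | lithium 2-acetyl-3-hydroxy-4,5,6-trimethoxyphenolate | [Li+].CC(=O)c1c(O)c(OC)c(OC)c(OC)c1[O-] | intermediate
15 | 1-[2-hydroxy-3,4,5-trimethoxy-6-({(1S)-1-[2-methoxy-6-(triisopropylsilyloxy)phenyl]prop-2-en-1-yl}oxy)phenyl]ethan-1-one | COc1cccc(O[Si](C(C)C)(C(C)C)C(C)C)c1[C@H](C=C)Oc1c(C(C)=O)c(O)c(OC)c(OC)c1OC | intermediate
16 | (1S)-1-[2-methoxy-6-(triisopropylsilyloxy)phenyl]prop-2-en-1-yl 3-(tert-butyldimethylsilyloxy)-2-[1-(tert-butyldimethylsilyloxy)vinyl]-4,5,6-trimethoxyphenyl ether | COc1cccc(O[Si](C(C)C)(C(C)C)C(C)C)c1[C@H](C=C)Oc1c(C(=C)O[Si](C)(C)C(C)(C)C)c(O[Si](C)(C)C(C)(C)C)c(OC)c(OC)c1OC | intermediate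
17 | (2S)-4,5-bis(tert-butyldimethylsilyloxy)-6,7,8-trimethoxy-2-[2-methoxy-6-(triisopropylsilyloxy)phenyl]-2H-chromene | COc1cccc(O[Si](C(C)C)(C(C)C)C(C)C)c1[C@@H]1C=C(O[Si](C)(C)C(C)(C)C)c2c(O[Si](C)(C)C(C)(C)C)c(OC)c(OC)c(OC)c2O1 | intermediate
18 | (2S)-5-hydroxy-2-(2-hydroxy-6-methoxyphenyl)-6,7,8-trimethoxychroman-4-one | COc1cccc(O)c1[C@@H]1CC(=O)c2c(O)c(OC)c(OC)c(OC)c2O1 | target

## Step count and least certain steps

Total step count: 11. Longest linear sequence: 8 steps (steps 4 to 11, from 8 to 18).

**Step 10 (key step).** The most likely failure is that the catalyst loads on the vinyl group but the ring does not close. The enol ether is twisted out of the plane of ring A by its two ortho neighbours, and closure builds peri strain between the silyloxy groups at C4 and C5. The stalled alkylidene would then decay to hydride species that migrate the allylic double bond, or the substrate would dimerise through its vinyl groups. The fallback replaces the metathesis by an oxa-Michael closure and sets out from 7 and 8. 7 is converted with NaH and MOMCl into 1-[2,6-bis(methoxymethoxy)-3,4,5-trimethoxyphenyl]ethan-1-one F1, and 8 with BnBr and K2CO3 into 2-(benzyloxy)-6-methoxybenzaldehyde F2. Claisen–Schmidt condensation (KOH, EtOH) should give (E)-3-[2-(benzyloxy)-6-methoxyphenyl]-1-[2,6-bis(methoxymethoxy)-3,4,5-trimethoxyphenyl]prop-2-en-1-one F3. HCl in MeOH removes both acetals to give (E)-3-[2-(benzyloxy)-6-methoxyphenyl]-1-(2,6-dihydroxy-3,4,5-trimethoxyphenyl)prop-2-en-1-one F4, which NaOAc in hot EtOH closes to racemic 2-[2-(benzyloxy)-6-methoxyphenyl]-5-hydroxy-6,7,8-trimethoxychroman-4-one F5. Preparative chromatography on a chiral stationary phase gives (2S)-2-[2-(benzyloxy)-6-methoxyphenyl]-5-hydroxy-6,7,8-trimethoxychroman-4-one F6, and hydrogenolysis (H2, Pd/C, EtOAc) comes back to the route at 18. The price is that the stereocentre is resolved and not synthesised; the unwanted enantiomer can be re-equilibrated through the chalcone with base and recycled.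

**Step 8.** The most likely failure is attack of the aryloxide at the unhindered CH2 terminus (linear ether) or poor facial selectivity, because the di-ortho-substituted aryl group is twisted out of conjugation with the allyl unit and shields the branched terminus. In addition, the chelation-stabilised aryloxide is a good leaving group, so re-ionisation of the product may erode regio- and enantiopurity, and transfer of the methoxycarbonyl group to the aryloxide would consume 13. The fallback replaces the allyl electrophile by a propargyl one, which has no linear isomer, and sets out from 9 and 7. Addition of HC≡CMgBr to 9 gives racemic 1-[2-methoxy-6-(triisopropylsilyloxy)phenyl]prop-2-yn-1-ol F7, and Ac2O, Et3N and DMAP give 1-[2-methoxy-6-(triisopropylsilyloxy)phenyl]prop-2-yn-1-yl acetate F8. Enantioselective propargylic etherification of 7 with F8, through a copper allenylidene formed from CuOTf·0.5C6H6, a chiral 2,6-bis(oxazolinyl)pyridine ligand and i-Pr2NEt in a non-nucleophilic solvent, should give 1-[2-hydroxy-3,4,5-trimethoxy-6-({(1S)-1-[2-methoxy-6-(triisopropylsilyloxy)phenyl]prop-2-yn-1-yl}oxy)phenyl]ethan-1-one F9. Semihydrogenation (H2, Pd/CaCO3 poisoned with Pb(OAc)2, quinoline) comes back to the route at 15.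

**Step 9.** The most likely failure is Lewis-acid ionisation of the benzylic, allylic C2–O1 bond by the silyl triflate, leading to racemisation or a 1,3-shift of the aryloxy group to the cinnamyl position. Incomplete enolisation is the second risk, once the ketone is flanked by two ortho substituents. The fallback is stepwise and base-mediated and sets out from 15. TBSCl and imidazole in DMF silylate only the phenol to give 1-[2-(tert-butyldimethylsilyloxy)-3,4,5-trimethoxy-6-({(1S)-1-[2-methoxy-6-(triisopropylsilyloxy)phenyl]prop-2-en-1-yl}oxy)phenyl]ethan-1-one F10. Deprotonation with KN(SiMe3)2 in THF at −78 °C and O-silylation of the potassium enolate with TBSCl comes back to the route at 16.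

**Step 3.** The most likely failure is loss of regiocontrol in the ether cleavage: once the phenol oxygen is bound to boron, the methoxyl next to it can be cleaved through a five-membered chelate, or the second carbonyl-flanked ether resists. The fallback postpones the demethylation to the end and leaves out 7; it sets out from 6. 6 is deprotonated with LiN(SiMe3)2 and allylated with 13 under the conditions of step 8 to give 1-[2,3,4,5-tetramethoxy-6-({(1S)-1-[2-methoxy-6-(triisopropylsilyloxy)phenyl]prop-2-en-1-yl}oxy)phenyl]ethan-1-one F11. TBSOTf and Et3N give (1S)-1-[2-methoxy-6-(triisopropylsilyloxy)phenyl]prop-2-en-1-yl 2-[1-(tert-butyldimethylsilyloxy)vinyl]-3,4,5,6-tetramethoxyphenyl ether F12. The metathesis of step 10 gives (2S)-4-(tert-butyldimethylsilyloxy)-5,6,7,8-tetramethoxy-2-[2-methoxy-6-(triisopropylsilyloxy)phenyl]-2H-chromene F13. Bu4NF with AcOH gives (2S)-2-(2-hydroxy-6-methoxyphenyl)-5,6,7,8-tetramethoxychroman-4-one F14. BCl3 in CH2Cl2 at −78 °C then cleaves the C5 methyl ether by chelation and comes back to the route at 18. The price is that a Lewis acid meets the finished flavanone.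

## Further compounds

F1 | step 10 | 1-[2,6-bis(methoxymethoxy)-3,4,5-trimethoxyphenyl]ethan-1-one | CC(=O)c1c(OCOC)c(OC)c(OC)c(OC)c1OCOC
F2 | step 10 | 2-(benzyloxy)-6-methoxybenzaldehyde | COc1cccc(OCc2ccccc2)c1C=O
F3 | step 10 | (E)-3-[2-(benzyloxy)-6-methoxyphenyl]-1-[2,6-bis(methoxymethoxy)-3,4,5-trimethoxyphenyl]prop-2-en-1-one | COCOc1c(OC)c(OC)c(OC)c(OCOC)c1C(=O)/C=C/c1c(OC)cccc1OCc1ccccc1
F4 | step 10 | (E)-3-[2-(benzyloxy)-6-methoxyphenyl]-1-(2,6-dihydroxy-3,4,5-trimethoxyphenyl)prop-2-en-1-one | COc1c(O)c(C(=O)/C=C/c2c(OC)cccc2OCc2ccccc2)c(O)c(OC)c1OC
F5 | step 10 | racemic 2-[2-(benzyloxy)-6-methoxyphenyl]-5-hydroxy-6,7,8-trimethoxychroman-4-one | COc1cccc(OCc2ccccc2)c1C1CC(=O)c2c(O)c(OC)c(OC)c(OC)c2O1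
F6 | step 10 | (2S)-2-[2-(benzyloxy)-6-methoxyphenyl]-5-hydroxy-6,7,8-trimethoxychroman-4-one | COc1cccc(OCc2ccccc2)c1[C@@H]1CC(=O)c2c(O)c(OC)c(OC)c(OC)c2O1
F7 | step 8 | racemic 1-[2-methoxy-6-(triisopropylsilyloxy)phenyl]prop-2-yn-1-ol | COc1cccc(O[Si](C(C)C)(C(C)C)C(C)C)c1C(O)C#C
F8 | step 8 | racemic 1-[2-methoxy-6-(triisopropylsilyloxy)phenyl]prop-2-yn-1-yl acetate | COc1cccc(O[Si](C(C)C)(C(C)C)C(C)C)c1C(OC(C)=O)C#C
F9 | step 8 | 1-[2-hydroxy-3,4,5-trimethoxy-6-({(1S)-1-[2-methoxy-6-(triisopropylsilyloxy)phenyl]prop-2-yn-1-yl}oxy)phenyl]ethan-1-one | COc1cccc(O[Si](C(C)C)(C(C)C)C(C)C)c1[C@H](C#C)Oc1c(C(C)=O)c(O)c(OC)c(OC)c1OC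
F10 | step 9 | 1-[2-(tert-butyldimethylsilyloxy)-3,4,5-trimethoxy-6-({(1S)-1-[2-methoxy-6-(triisopropylsilyloxy)phenyl]prop-2-en-1-yl}oxy)phenyl]ethan-1-one | COc1cccc(O[Si](C(C)C)(C(C)C)C(C)C)c1[C@H](C=C)Oc1c(C(C)=O)c(O[Si](C)(C)C(C)(C)C)c(OC)c(OC)c1OC
F11 | step 3 | 1-[2,3,4,5-tetramethoxy-6-({(1S)-1-[2-methoxy-6-(triisopropylsilyloxy)phenyl]prop-2-en-1-yl}oxy)phenyl]ethan-1-one | COc1cccc(O[Si](C(C)C)(C(C)C)C(C)C)c1[C@H](C=C)Oc1c(C(C)=O)c(OC)c(OC)c(OC)c1OC
F12 | step 3 | (1S)-1-[2-methoxy-6-(triisopropylsilyloxy)phenyl]prop-2-en-1-yl 2-[1-(tert-butyldimethylsilyloxy)vinyl]-3,4,5,6-tetramethoxyphenyl ether | COc1cccc(O[Si](C(C)C)(C(C)C)C(C)C)c1[C@H](C=C)Oc1c(C(=C)O[Si](C)(C)C(C)(C)C)c(OC)c(OC)c(OC)c1OC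
F13 | step 3 | (2S)-4-(tert-butyldimethylsilyloxy)-5,6,7,8-tetramethoxy-2-[2-methoxy-6-(triisopropylsilyloxy)phenyl]-2H-chromene | COc1cccc(O[Si](C(C)C)(C(C)C)C(C)C)c1[C@@H]1C=C(O[Si](C)(C)C(C)(C)C)c2c(OC)c(OC)c(OC)c(OC)c2O1
F14 | step 3 | (2S)-2-(2-hydroxy-6-methoxyphenyl)-5,6,7,8-tetramethoxychroman-4-one | COc1cccc(O)c1[C@@H]1CC(=O)c2c(OC)c(OC)c(OC)c(OC)c2O1
A1 | alternative 1 | cyclobut-2-en-1-one | O=C1C=CC1
A2 | alternative 1 | (2S)-5,6,7,8-tetramethoxy-2-(methoxyethynyl)chroman-4-one | COC#C[C@@H]1CC(=O)c2c(OC)c(OC)c(OC)c(OC)c2O1
A3 | alternative 1 | (2S)-2-(2-hydroxy-6-methoxyphenyl)-5,6,7,8-tetramethoxychroman-4-one | COc1cccc(O)c1[C@@H]1CC(=O)c2c(OC)c(OC)c(OC)c(OC)c2O1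
A4 | alternative 2 | 2-[(3S)-3-(2-benzyloxy-6-methoxyphenyl)-3-hydroxypropanoyl]-5,6-dimethoxy-1,4-benzoquinone | COC1=C(OC)C(=O)C(C(=O)C[C@H](O)c2c(OC)cccc2OCc2ccccc2)=CC1=O
A5 | alternative 2 | (2S)-2-(2-benzyloxy-6-methoxyphenyl)-5,8-dihydroxy-6,7-dimethoxychroman-4-one | COc1cccc(OCc2ccccc2)c1[C@@H]1CC(=O)c2c(O)c(OC)c(OC)c(O)c2O1
A6 | alternative 3 | dimethyl squarate (3,4-dimethoxycyclobut-3-ene-1,2-dione) | COC1=C(OC)C(=O)C1=O
A7 | alternative 3 | 4-[(2S,4S)-2-(2-benzyloxy-6-methoxyphenyl)-4-(tert-butyldimethylsilyloxy)-3,4-dihydro-2H-pyran-5-yl]-2,3,4-trimethoxycyclobut-2-en-1-one | COc1cccc(OCc2ccccc2)c1[C@@H]1C[C@H](O[Si](C)(C)C(C)(C)C)C(C2(OC)C(OC)=C(OC)C2=O)=CO1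
A8 | alternative 3 | (2S,4S)-2-(2-benzyloxy-6-methoxyphenyl)-4-(tert-butyldimethylsilyloxy)-5,6,7-trimethoxychroman-8-ol | COc1cccc(OCc2ccccc2)c1[C@@H]1C[C@H](O[Si](C)(C)C(C)(C)C)c2c(OC)c(OC)c(OC)c(O)c2O1
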